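Ring A is made last by cutting C4a–C5 and C8–C8a. Its carbons C5–C8, with para oxygens at C5/C8 and the vicinal methoxy pair at C6/C7, are the four carbons of dimethyl squarate. C4a–C8a is the only free CH=CH unit (C5=C6) of a monocyclic 4-pyranone (ring C) that already carries O1, the C2 anisyl group, C3-OMe and C4=O. Heating a 4-hydroxycyclobutenone that bears this pyranone on its carbinol carbon opens the four-membered ring to a vinylketene and closes ring A onto pyranone C6 in one operation, giving the 5,8-hydroquinone with all four oxygens in place. Ring C comes from furfural by Achmatowicz ring expansion.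

Key step: step 9

Remark: the target has no stereocentre; every sp3 stereocentre formed on the way is carried as a racemate or diastereomer mixture and is destroyed later.

Step 1
Reactants: 1 furfural; 2 4-methoxyphenylmagnesium bromide (THF solution)
Product: 3 (furan-2-yl)(4-methoxyphenyl)methanol (racemic)
Conditions: THF, 0 °C to rt; then sat. aq NH4Cl
Reagents that add atoms: none
Why: Grignard 1,2-addition of the arylmagnesium bromide to the aldehyde should be clean, and the carbinol stereocentre forms without control, which does not matter because it becomes sp2 later.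

Step 2
Reactants: 3 (furan-2-yl)(4-methoxyphenyl)methanol
Product: 4 6-hydroxy-2-(4-methoxyphenyl)-2H-pyran-3(6H)-one (racemic, mixture of diastereomers)
Conditions: N-bromosuccinimide (1.05 equiv), NaHCO3, THF/H2O (4:1), 0 °C
Reagents that add atoms: water (O)
Why: Achmatowicz rearrangement, in which the buffered bromonium source oxidises the electron-rich furan in preference to the anisyl ring and water supplies the new oxygen, so the six-membered hemiacetal should form as an uncontrolled anomeric mixture.

Step 3
Reactants: 4 6-hydroxy-2-(4-methoxyphenyl)-2H-pyran-3(6H)-one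
Product: 5 6-methoxy-2-(4-methoxyphenyl)-2H-pyran-3(6H)-one (mixture of diastereomers)
Conditions: HC(OMe)3, BF3·OEt2 (cat.), Et2O, 0 °C to rt
Reagents that add atoms: trimethyl orthoformate (COC(OC)OC)
Why: Lewis-acid-catalysed acetalisation through the ring oxocarbenium ion masks the hemiacetal against ring opening in the basic epoxidation that follows; the anomer ratio is immaterial.

Step 4
Reactants: 5 6-methoxy-2-(4-methoxyphenyl)-2H-pyran-3(6H)-one
Product: 6 2-methoxy-4-(4-methoxyphenyl)-3,7-dioxabicyclo[4.1.0]heptan-5-one (the 4,5-epoxide of 5, mixture of diastereomers)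
Conditions: 30% aq H2O2, NaOH (cat.), MeOH, 0 °C
Reagents that add atoms: hydrogen peroxide (OO)
Why: Weitz–Scheffer nucleophilic epoxidation of the enone, in which hydroperoxide adds to the β-carbon and the enolate closes the oxirane, expected mainly anti to the neighbouring methoxy group, a configuration that is lost again in the next step.

Step 5
Reactants: 6 2-methoxy-4-(4-methoxyphenyl)-3,7-dioxabicyclo[4.1.0]heptan-5-one
Product: 7 3-hydroxy-2-(4-methoxyphenyl)-4H-pyran-4-one
Conditions: 2 M aq H2SO4, 1,4-dioxane, 90 °C
Reagents that add atoms: none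
Why: Acid-promoted isomerisation of the α,β-epoxy ketone to the 3,4-dione level, β-elimination of methanol from the acetal carbon and enolisation at C2 should aromatise the ring, the same sequence that converts furyl carbinols into maltol-type γ-pyranones; all stereocentres disappear.

Step 6
Reactants: 7 3-hydroxy-2-(4-methoxyphenyl)-4H-pyran-4-one
Product: 8 3-methoxy-2-(4-methoxyphenyl)-4H-pyran-4-one
Conditions: MeI, K2CO3, acetone, reflux
Reagents that add atoms: iodomethane (CI)
Why: Williamson O-methylation of the acidic enolic hydroxyl, the only nucleophilic site in the molecule.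

Step 7
Reactants: 8 3-methoxy-2-(4-methoxyphenyl)-4H-pyran-4-one
Product: 9 5-iodo-3-methoxy-2-(4-methoxyphenyl)-4H-pyran-4-one
Conditions: I2, pyridine, CHCl3, rt to 40 °C; then aq Na2S2O3
Reagents that add atoms: iodine (II)
Why: Base-mediated α-iodination of an enone by addition–iodination–elimination: pyridine adds reversibly to the unhindered C6, the enolate is iodinated at C5 and pyridine leaves, so iodine should enter the only CH next to the carbonyl while the anisyl ring, deactivated by conjugation with the pyranone, is not attacked.

Step 8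
Reactants: 9 5-iodo-3-methoxy-2-(4-methoxyphenyl)-4H-pyran-4-one; 10 dimethyl squarate
Product: 12 4-hydroxy-2,3-dimethoxy-4-[5-methoxy-6-(4-methoxyphenyl)-4-oxo-4H-pyran-3-yl]cyclobut-2-en-1-one (racemic), via pyranonylmagnesium chloride 11 (not isolated)
Conditions: i-PrMgCl·LiCl, THF, −40 °C; cannulation into 10 (1.5 equiv), THF, −78 °C; sat. aq NH4Cl at −78 °C; rapid filtration through Et3N-deactivated silica
Reagents that add atoms: none
Why: Iodine–magnesium exchange on the α-iodoenone (as known for 3-iodochromones) gives a carbonyl-chelated alkenylmagnesium that is kept cold to suppress ring opening by β-elimination of the ring oxygen, and its Grignard 1,2-addition to one of the two equivalent squarate carbonyls (inverse addition, excess squarate, neutral work-up) should stop at the mono-adduct, whose quaternary carbinol carbon forms as a racemate.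

Step 9
Reactants: 12 4-hydroxy-2,3-dimethoxy-4-[5-methoxy-6-(4-methoxyphenyl)-4-oxo-4H-pyran-3-yl]cyclobut-2-en-1-one
Product: 15 5,8-dihydroxy-3,6,7-trimethoxy-2-(4-methoxyphenyl)-4H-chromen-4-one, via vinylketene 13 (not isolated), via cyclohexadienone 14 (not isolated)
Conditions: degassed p-xylene, 138 °C, argon; crude washed with aq Na2S2O4 and taken on directly
Reagents that add atoms: none
Why: Heat breaks the cyclobutenone C1–C4 bond by 4π conrotatory electrocyclic ring opening to vinylketene 13, the hydroxyl rotating outward so that the pyranonyl group ends up on the ketene side. The dienylketene formed by the ketene, the former squarate C=C and the pyranone C5=C6 then undergoes 6π disrotatory electrocyclisation, the ketene carbon bonding to pyranone C6 (the future C8–C8a bond) and closing ring A as a six-membered carbocycle fused to ring C; enolisation of dienone 14 gives the 5,8-hydroquinone. The closest known reaction type is the Moore rearrangement of 4-aryl- and 4-alkenyl-4-hydroxycyclobutenones derived from squarate esters to annulated hydroquinones, applied here with the pyranone C5=C6 bond as the alkenyl unit. No stereocentre survives: the quaternary carbon of 12 becomes sp2 on ring opening and the C8a–H centre of 14 is erased by tautomerisation. The step needs outward rotation of the hydroxyl, which the donor torquoselectivity of thermal cyclobutenone opening provides and which keeps the hydroxyl from adding to the ketene (furanone formation), and closure at C6 only, which is secured because the other neighbour of C5 is the C4 carbonyl carbon and C6 carries the hydrogen needed for aromatisation.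

Step 10
Reactants: 15 5,8-dihydroxy-3,6,7-trimethoxy-2-(4-methoxyphenyl)-4H-chromen-4-one
Product: 16 3-methoxytangeretin (3,5,6,7,8-pentamethoxy-2-(4-methoxyphenyl)-4H-chromen-4-one)
Conditions: Me2SO4 (excess), K2CO3, acetone, reflux, argon
Reagents that add atoms: dimethyl sulfate (COS(=O)(=O)OC)
Why: Williamson O-methylation of both phenols, in which the free 8-hydroxyl should react quickly and the hydrogen-bonded 5-hydroxyl needs the excess reagent and prolonged reflux, while exclusion of air keeps the hydroquinone dianion from oxidising to the 5,8-quinone.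

Compound list
1 | furfural (furan-2-carbaldehyde) | O=Cc1ccco1 | starting material
2 | 4-methoxyphenylmagnesium bromide (THF solution) | COc1ccc([Mg]Br)cc1 | starting material
3 | (furan-2-yl)(4-methoxyphenyl)methanol, racemic | COc1ccc(C(O)c2ccco2)cc1 | intermediate
4 | 6-hydroxy-2-(4-methoxyphenyl)-2H-pyran-3(6H)-one, racemic, mixture of diastereomers | COc1ccc(C2OC(O)C=CC2=O)cc1 | intermediate
5 | 6-methoxy-2-(4-methoxyphenyl)-2H-pyran-3(6H)-one, racemic, mixture of diastereomers | COc1ccc(C2OC(OC)C=CC2=O)cc1 | intermediate
6 | 2-methoxy-4-(4-methoxyphenyl)-3,7-dioxabicyclo[4.1.0]heptan-5-one, racemic, mixture of diastereomers | COc1ccc(C2OC(OC)C3OC3C2=O)cc1 | intermediate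
7 | 3-hydroxy-2-(4-methoxyphenyl)-4H-pyran-4-one | COc1ccc(-c2occc(=O)c2O)cc1 | intermediate
8 | 3-methoxy-2-(4-methoxyphenyl)-4H-pyran-4-one | COc1ccc(-c2occc(=O)c2OC)cc1 | intermediate
9 | 5-iodo-3-methoxy-2-(4-methoxyphenyl)-4H-pyran-4-one | COc1ccc(-c2occ(I)c(=O)c2OC)cc1 | intermediate
10 | dimethyl squarate (3,4-dimethoxycyclobut-3-ene-1,2-dione) | COC1=C(OC)C(=O)C1=O | starting material
11 | [5-methoxy-6-(4-methoxyphenyl)-4-oxo-4H-pyran-3-yl]magnesium chloride, LiCl complex, formed in the flask | COc1ccc(-c2occ([Mg]Cl)c(=O)c2OC)cc1 | intermediate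
12 | 4-hydroxy-2,3-dimethoxy-4-[5-methoxy-6-(4-methoxyphenyl)-4-oxo-4H-pyran-3-yl]cyclobut-2-en-1-one, racemic | COc1ccc(-c2occ(C3(O)C(OC)=C(OC)C3=O)c(=O)c2OC)cc1 | intermediate
13 | (3Z)-4-hydroxy-2,3-dimethoxy-4-[5-methoxy-6-(4-methoxyphenyl)-4-oxo-4H-pyran-3-yl]buta-1,3-dien-1-one (vinylketene), formed in the flask | COC(=C=O)/C(OC)=C(/O)c1coc(-c2ccc(OC)cc2)c(OC)c1=O | intermediate
14 | 5-hydroxy-3,6,7-trimethoxy-2-(4-methoxyphenyl)-4H-chromene-4,8(8aH)-dione, racemic, formed in the flask | COc1ccc(C2=C(OC)C(=O)C3=C(O)C(OC)=C(OC)C(=O)C3O2)cc1 | intermediate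
15 | 5,8-dihydroxy-3,6,7-trimethoxy-2-(4-methoxyphenyl)-4H-chromen-4-one | COc1ccc(-c2oc3c(O)c(OC)c(OC)c(O)c3c(=O)c2OC)cc1 | intermediate
16 | 3-methoxytangeretin (3,5,6,7,8-pentamethoxy-2-(4-methoxyphenyl)-4H-chromen-4-one) | COc1ccc(-c2oc3c(OC)c(OC)c(OC)c(OC)c3c(=O)c2OC)cc1 | target

Total step count: 10. Longest linear sequence: 10 steps (furfural 1 to target 16; dimethyl squarate 10 is bought and enters at step 8).

Steps most likely to fail

Step 9 (ring expansion). The hydroxyl may rotate inward or add to the ketene, diverting the vinylketene to a furanone, and the electron-rich hydroquinone may oxidise and degrade at the reaction temperature. The fallback sets out from 12 and comes back at 16. The tertiary hydroxyl of 12 would be methylated (MeI, Ag2O, K2CO3, MeCN, rt) to 2,3,4-trimethoxy-4-[5-methoxy-6-(4-methoxyphenyl)-4-oxo-4H-pyran-3-yl]cyclobut-2-en-1-one F1. With no free hydroxyl the ketene cannot be trapped internally, and the same thermolysis in p-xylene should give 8-hydroxy-3,5,6,7-tetramethoxy-2-(4-methoxyphenyl)-4H-chromen-4-one F2. This monophenol is not a hydroquinone and already carries the 5-methoxy group, so methylation of its unchelated 8-hydroxyl (Me2SO4, K2CO3, acetone) gives 16.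

Step 8 (metalation and squarate addition). The C5-magnesiated pyranone may ring-open by β-elimination of the ring oxygen, or the exchange reagent may attack the pyranone, before the carbanion meets the squarate. The fallback sets out from 8 and comes back at 15, so iodide 9 is not needed. Deprotonation of 8 with TMPMgCl·LiCl (THF, −40 °C) at C6, the CH next to the ring oxygen, should give [5-methoxy-6-(4-methoxyphenyl)-4-oxo-4H-pyran-2-yl]magnesium chloride F3, an α-oxygenated alkenylmagnesium with no β-leaving group. Addition to 10 at −78 °C and a cold NH4Cl quench should give the regioisomeric carbinol 4-hydroxy-2,3-dimethoxy-4-[5-methoxy-6-(4-methoxyphenyl)-4-oxo-4H-pyran-2-yl]cyclobut-2-en-1-one F4. Because both alkene carbons of the squarate carry methoxy groups, thermolysis of F4 (the ketene carbon now closing on C5 and forming the C4a–C5 bond) leads to the same hydroquinone 15. Any metalation at C5 instead would simply give 11.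

Step 5 (epoxy ketone to hydroxypyranone). The acid-induced epoxide opening may take a ring-contraction path to a 2-aroyl-3-hydroxyfuran, or cleave the benzylic C2–O bond, instead of the hydride shift that leads to the pyranone. The fallback sets out from 5 and comes back at 7, so steps 4 and 5 are not needed; the oxidation level is set with halogen instead of peroxide. Br2 (1 equiv, CH2Cl2, −30 °C) would add across C4=C5 of 5 to give 4,5-dibromo-6-methoxy-2-(4-methoxyphenyl)oxan-3-one F5. Et3N would then eliminate HBr to 4-bromo-6-methoxy-2-(4-methoxyphenyl)-2H-pyran-3(6H)-one F6. Heating F6 in aqueous acid (acetal hydrolysis, dehydration and displacement of bromide by water at C4) should give 7, the halogen variant of the furyl carbinol to γ-pyranone conversion.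

Further compounds
F1 | step 9 | 2,3,4-trimethoxy-4-[5-methoxy-6-(4-methoxyphenyl)-4-oxo-4H-pyran-3-yl]cyclobut-2-en-1-one, racemic | COc1ccc(-c2occ(C3(OC)C(OC)=C(OC)C3=O)c(=O)c2OC)cc1
F2 | step 9 | 8-hydroxy-3,5,6,7-tetramethoxy-2-(4-methoxyphenyl)-4H-chromen-4-one | COc1ccc(-c2oc3c(O)c(OC)c(OC)c(OC)c3c(=O)c2OC)cc1
F3 | step 8 | [5-methoxy-6-(4-methoxyphenyl)-4-oxo-4H-pyran-2-yl]magnesium chloride | COc1ccc(-c2oc([Mg]Cl)cc(=O)c2OC)cc1
F4 | step 8 | 4-hydroxy-2,3-dimethoxy-4-[5-methoxy-6-(4-methoxyphenyl)-4-oxo-4H-pyran-2-yl]cyclobut-2-en-1-one, racemic | COc1ccc(-c2oc(C3(O)C(OC)=C(OC)C3=O)cc(=O)c2OC)cc1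
F5 | step 5 | 4,5-dibromo-6-methoxy-2-(4-methoxyphenyl)oxan-3-one, mixture of diastereomers | COc1ccc(C2OC(OC)C(Br)C(Br)C2=O)cc1
F6 | step 5 | 4-bromo-6-methoxy-2-(4-methoxyphenyl)-2H-pyran-3(6H)-one, mixture of diastereomers | COc1ccc(C2OC(OC)C=C(Br)C2=O)cc1
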